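2.00% is the trap ceiling C, the capture agent's charge over the starting material's charge, and each capture agent takes one intermediate A with no arrow leading back.

- winter: starting material 0.50 mM; protic impurity 0.250 mM; capture agent 0.0100 mM; time 20 s
- dawn: starting material 0.50 mM; protic impurity 0.250 mM; capture agent 0.0100 mM; time 40 s

    intermediate A + capture agent → trapped intermediate (k1 = 5100 M⁻¹ s⁻¹)
    starting material + protic impurity → quenched substrate (k2 = 150 M⁻¹ s⁻¹)
    starting material → intermediate A (k3 = 0.26 s⁻¹)
    intermediate A → intermediate B (k4 = 0.085 s⁻¹)
    intermediate B → product (k5 = 2.1 s⁻¹)

- which of the two there is more of at the end, winter (product / trapped intermediate)
- which of the two there is more of at the end, dawn (product / trapped intermediate)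
- how much product is there at the end, in percent of the starting material charged: winter
- how much product is there at the end, in percent of the starting material charged: dawn

**Turned round.** Trapped intermediate cannot pass C in winter or dawn, so the opposite mark needs product below C at the reading. I therefore ask where product ends and how fast it gets there.

**End state.** If intermediate A holds half the charge, the capture agent, the limiting reagent, has a pseudo-first-order life of 0.784 s, much shorter than the 20 s of winter, so I take the ceiling as filled. At the start, starting material goes to intermediate A 6.9 times as fast as to quenched substrate, a quenched share of 12.6%. Taking that share for the whole run, I put the product plateau near 85.4%, far above C.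

**The approach.** Intermediate A going to intermediate B has a half-life of 8.2 s, the longest of the chain. The steps before and after it add a lag of 4.32 s. If the plateau fills exponentially at that step's rate after the lag, I get 62.9% in winter and 81.3% in dawn. Both stand above C, so I mark product twice.

**The forecast.** It marks product in winter and product in dawn, with 63.3% and 82.4% of product, and it says “Trapped intermediate therefore caps at” the capture agent's charge. Its dawn figure is higher than mine.

**The flasks.** Winter holds 63.4% product, more than its 2.00% trapped intermediate, and dawn holds 82.4% against 2.00%. In winter the trapped share matches C, with capture agent at 0% of its charge. A neighbour of winter, charged 0.040 mM of capture agent, has a ceiling of 8.00%. It reads 8.00% trapped intermediate with 0% of its capture agent left, and 58.8% product after 20.0 s.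

The numbers come from no measurement; what happens was integrated by code.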